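**Plan**
- Retrosynthesis: the two acetates are removed; the C10 ketone is traced back to a C10≡C11 ring alkyne, hydrated through the C13 hydroxyl; the ring is cut at C10≡C11 (alkyne metathesis); the open chain is cut at C4–C5 and C3–C4 (two boron homologations), at C12–C13 (aldol) and at the two alkyne termini (aldehyde homologations).
- Forward: a C11–C3 boronic ester (fragment A, from a terpene ketone) and a C5–C10 carbamate (fragment B, from a terpene aldehyde) are joined through a one-carbon C4 unit; the only ring, the 14-membered carbocycle, is closed by alkyne metathesis, followed by desilylation, hydration and acetylation.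
- Stereochemistry: C1 and C8 come from the chiral pool, C12/C13 from an oxazolidinone-controlled syn-aldol, C4 and C5 from (−)- and (+)-sparteine-controlled carbenoid homologations (reagent control).
- Enabling feature: in the ring C1 (isopropenyl) to C14, the C10 carbonyl lies γ to the C13 oxygen (O–C13–C12–C11–C10). A C10≡C11 alkyne in the 14-membered ring is therefore a regiodefined ketone precursor (5-endo attack of O13 on C10), and alkyne metathesis leaves the isopropenyl C=C alone.

Key step: step 20

Assumption: ring atoms are numbered C1 (isopropenyl-bearing carbon), C2, C3, C4 (Me), C5 (OAc), C6, C7, C8 (Me), C9, C10 (C=O), C11, C12 (Me), C13 (OAc), C14, and this numbering is kept for the corresponding atoms of all intermediates and for the macrocycle names; the step 1 epoxide is drawn trans to the isopropenyl group, which is immaterial because both epoxide centres are destroyed in step 2.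

**Fragment A (C11–C3)**

Step 1
Reactants: 1 (R)-carvone
Product: 2 (1R,4R,6R)-1-methyl-4-(prop-1-en-2-yl)-7-oxabicyclo[4.1.0]heptan-2-one
Conditions: 35% H2O2, NaOH (cat.), MeOH, 0 °C
Reagents that add atoms: hydrogen peroxide OO
Why: Weitz–Scheffer nucleophilic epoxidation, in which hydroperoxide adds in conjugate fashion to the enone only, anti to the ring substituent, so the electron-rich isopropenyl alkene should be untouched.

Step 2
Reactants: 2 carvone epoxide
Product: 4 (3R)-5-oxo-3-(prop-1-en-2-yl)pentanoic acid, via keto diol 3 (not isolated)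
Conditions: H5IO6 (2.5 equiv), THF/H2O, 0 °C → rt
Reagents that add atoms: water O
Why: Periodic acid should first open the epoxide to the α,β-dihydroxy ketone and then cut both the glycol and the α-ketol bond (Malaprade-type cleavage), so that the methyl-bearing carbon leaves as acetic acid and the untouched, non-enolisable stereocentre (future C1) sits between a CH2CHO arm (C14/C13) and a CH2CO2H arm (C2/C3).

Step 3
Reactants: 4 aldehyde acid
Product: 5 tert-butyl (3R)-5-oxo-3-(prop-1-en-2-yl)pentanoate
Conditions: Cl3CC(=NH)OtBu (2 equiv), CH2Cl2/cyclohexane, rt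
Reagents that add atoms: tert-butyl 2,2,2-trichloroacetimidate CC(C)(C)OC(=N)C(Cl)(Cl)Cl
Why: Imidate O-alkylation of the carboxylic acid needs neither base nor strong acid, so aldehyde and alkene are spared, and the tert-butyl ester is chosen because it resists LiBH4 (step 6) and K2CO3/MeOH (step 8).

Step 4
Reactants: 5 aldehyde ester; 6 (S)-4-benzyl-3-propionyloxazolidin-2-one
Product: 9 tert-butyl (3R,5R,6S)-7-[(4S)-4-benzyl-2-oxo-1,3-oxazolidin-3-yl]-5-hydroxy-6-methyl-7-oxo-3-(prop-1-en-2-yl)heptanoate, via boron enolate 7 (not isolated), via boron aldolate 8 (not isolated)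
Conditions: 6, Bu2BOTf, iPr2NEt, CH2Cl2, 0 °C; then 5, −78 → 0 °C; pH 7 buffer, MeOH, 30% H2O2
Reagents that add atoms: none
Why: Evans syn-aldol, in which the (Z)-dibutylboron enolate adds to the aldehyde through a Zimmerman–Traxler chair on the enolate face away from the benzyl group, setting C12 and C13 together (2S,3R in the acyl chain, syn) under auxiliary control with the remote C1 centre and the ester as spectators.

Step 5
Reactants: 9 aldol adduct
Product: 10 tert-butyl (3R,5R,6S)-7-[(4S)-4-benzyl-2-oxo-1,3-oxazolidin-3-yl]-5-[(tert-butyldimethylsilyl)oxy]-6-methyl-7-oxo-3-(prop-1-en-2-yl)heptanoate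
Conditions: TBSOTf, 2,6-lutidine, CH2Cl2, −78 → 0 °C
Reagents that add atoms: tert-butyldimethylsilyl triflate CC(C)(C)[Si](C)(C)OS(=O)(=O)C(F)(F)F
Why: Silyl triflate silylation of the hindered aldol hydroxyl blocks retro-aldol and elimination in later steps, and the low temperature should spare the tert-butyl ester.

Step 6
Reactants: 10 silylated imide
Product: 11 tert-butyl (3R,5R,6R)-5-[(tert-butyldimethylsilyl)oxy]-7-hydroxy-6-methyl-3-(prop-1-en-2-yl)heptanoate
Conditions: LiBH4, MeOH (1 equiv), THF, 0 °C
Reagents that add atoms: none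
Why: Reductive auxiliary removal, in which hydride attacks the activated imide carbonyl far faster than the tert-butyl ester, giving the C11 primary alcohol without touching C12.

Step 7
Reactants: 11 primary alcohol
Product: 12 tert-butyl (3R,5R,6S)-5-[(tert-butyldimethylsilyl)oxy]-6-methyl-7-oxo-3-(prop-1-en-2-yl)heptanoate
Conditions: Dess–Martin periodinane, NaHCO3, CH2Cl2, 0 °C → rt
Reagents that add atoms: none
Why: Dess–Martin oxidation under buffered, non-basic conditions should give the α-methyl aldehyde without epimerising C12 or eliminating the β-silyloxy group.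

Step 8
Reactants: 12 aldehyde
Product: 13 tert-butyl (3R,5R,6R)-5-[(tert-butyldimethylsilyl)oxy]-6-methyl-3-(prop-1-en-2-yl)oct-7-ynoate
Conditions: dimethyl (1-diazo-2-oxopropyl)phosphonate, K2CO3, MeOH, 0 °C → rt
Reagents that add atoms: dimethyl (1-diazo-2-oxopropyl)phosphonate COP(=O)(OC)C(=[N+]=[N-])C(C)=O
Why: Ohira–Bestmann (Seyferth–Gilbert) homologation, in which the diazomethylphosphonate anion formed in the flask adds to the aldehyde and loss of phosphate and N2 with a 1,2-hydride shift makes C11 an alkyne carbon, the mild base being expected to leave C12 intact.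

Step 9
Reactants: 13 alkynyl ester
Product: 14 (3S,5R,6R)-5-[(tert-butyldimethylsilyl)oxy]-6-methyl-3-(prop-1-en-2-yl)oct-7-yn-1-ol
Conditions: LiAlH4, Et2O, 0 °C
Reagents that add atoms: none
Why: LiAlH4 reduces the tert-butyl ester to the C3 primary alcohol, while the silyl ether, the alkene and the terminal alkyne are inert to hydride.

Step 10
Reactants: 14 terminal alkynol
Product: 16 (3S,5R,6R)-5-[(tert-butyldimethylsilyl)oxy]-6-methyl-3-(prop-1-en-2-yl)non-7-yn-1-ol, via dilithio alkoxide acetylide 15 (not isolated)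
Conditions: nBuLi (2.1 equiv), THF, −78 → −20 °C; MeI (1.1 equiv), −78 °C → rt
Reagents that add atoms: iodomethane CI
Why: Acetylide alkylation, in which the carbon centre of the dianion is far more nucleophilic than the lithium alkoxide in THF, so one equivalent of MeI should install the methyl cap needed for alkyne metathesis.

Step 11
Reactants: 16 methyl-capped alkynol
Product: 17 tert-butyl{[(4R,5R,7R)-9-iodo-4-methyl-7-(prop-1-en-2-yl)non-2-yn-5-yl]oxy}dimethylsilane
Conditions: I2, PPh3, imidazole, CH2Cl2, 0 °C → rt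
Reagents that add atoms: iodine II
Why: Appel-type iodination converts the unhindered primary alcohol to the iodide by SN2 displacement of the oxyphosphonium group without affecting the silyl ether or the unsaturation.

Step 12
Reactants: 17 primary iodide
Product: 19 tert-butyldimethyl{[(4R,5R,7S)-4-methyl-7-(prop-1-en-2-yl)-9-(4,4,5,5-tetramethyl-1,3,2-dioxaborolan-2-yl)non-2-yn-5-yl]oxy}silane, via primary alkyllithium 18 (not isolated)
Conditions: tBuLi (2.1 equiv), Et2O, −78 °C; then iPrOBpin, −78 °C → rt
Reagents that add atoms: 2-isopropoxy-4,4,5,5-tetramethyl-1,3,2-dioxaborolane CC(C)OB1OC(C)(C)C(C)(C)O1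
Why: Iodine–lithium exchange is faster than any deprotonation at −78 °C, and the primary alkyllithium is trapped by the borate to give the pinacol boronic ester after loss of isopropoxide.

**Fragment B (C5–C10)**

Step 13
Reactants: 20 (S)-citronellal
Product: 21 (4S)-4,8-dimethylnon-7-en-1-yne
Conditions: dimethyl (1-diazo-2-oxopropyl)phosphonate, K2CO3, MeOH, rt
Reagents that add atoms: dimethyl (1-diazo-2-oxopropyl)phosphonate COP(=O)(OC)C(=[N+]=[N-])C(C)=O
Why: Ohira–Bestmann homologation as in step 8 turns the aldehyde carbon (C10) into an alkyne carbon, and C8 is β to the carbonyl and cannot epimerise.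

Step 14
Reactants: 21 terminal enyne
Product: 23 (5S)-5,9-dimethyldec-8-en-2-yne, via lithium acetylide 22 (not isolated)
Conditions: nBuLi, THF, −78 °C; MeI, −78 °C → rt
Reagents that add atoms: iodomethane CI
Why: Deprotonation of the terminal alkyne and SN2 methylation of the acetylide installs the second methyl cap.

Step 15
Reactants: 23 methyl-capped enyne
Product: 25 (4S)-4-methyloct-6-yn-1-ol, via alkynal 24 (not isolated)
Conditions: O3, CH2Cl2/MeOH, −78 °C (Sudan Red 7B end point); then NaBH4, −78 °C → rt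
Reagents that add atoms: ozone [O-][O+]=O
Why: Ozonolysis with reductive work-up, in which ozone attacks the electron-rich trisubstituted alkene far faster than the internal alkyne and borohydride reduces the resulting aldehyde in the same flask to the C5 alcohol.

Step 16
Reactants: 25 alkynol
Product: 26 (4S)-4-methyloct-6-yn-1-yl N,N-diisopropylcarbamate
Conditions: iPr2NCOCl, Et3N, CH2Cl2, reflux
Reagents that add atoms: N,N-diisopropylcarbamoyl chloride CC(C)N(C(C)C)C(Cl)=O
Why: O-acylation of the primary alcohol gives the hindered carbamate that directs and stabilises α-lithiation at C5.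

**Union and endgame**

Step 17
Reactants: 19 primary boronic ester; 27 ethyl N,N-diisopropylcarbamate
Product: 30 tert-butyldimethyl{[(4R,5R,7S,10R)-4-methyl-7-(prop-1-en-2-yl)-10-(4,4,5,5-tetramethyl-1,3,2-dioxaborolan-2-yl)undec-2-yn-5-yl]oxy}silane, via lithiated ethyl carbamate 28 (not isolated), via boronate complex 29 (not isolated)
Conditions: 27, sBuLi, (−)-sparteine, Et2O, −78 °C, 5 h; then 19, −78 °C; MgBr2·OEt2, then reflux
Reagents that add atoms: none
Why: Sparteine-mediated carbamate lithiation–borylation (Matteson-type 1,2-metallate rearrangement), in which sBuLi/(−)-sparteine removes the pro-S proton of 27, the configurationally stable carbenoid is borylated with retention and the C3 group then migrates from boron to carbon with inversion, fixing C4 as R under reagent control.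

Step 18
Reactants: 30 secondary boronic ester; 26 carbamate
Product: 34 (5S,8S,9R,12S,14R,15R)-14-[(tert-butyldimethylsilyl)oxy]-5,9,15-trimethyl-12-(prop-1-en-2-yl)octadeca-2,16-diyn-8-ol, via lithiated carbamate 31 (not isolated), via boronate complex 32 (not isolated), via C5 boronic ester 33 (not isolated)
Conditions: 26, sBuLi, (+)-sparteine, Et2O, −78 °C, 5 h; then 30, −78 °C; MgBr2·OEt2, reflux; then NaOH, 30% H2O2, THF, 0 °C → rt
Reagents that add atoms: hydrogen peroxide OO
Why: A second lithiation–borylation, now with (+)-sparteine to give the mirror-image carbenoid, followed by retentive borylation, invertive migration of C4 (itself with retention) and stereoretentive C–B oxidation, should set C5 as S, anti to the C4 methyl, independently of substrate bias.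

Step 19
Reactants: 34 secondary alcohol
Product: 35 (4R,5R,7S,10R,11S,14S)-5,11-bis[(tert-butyldimethylsilyl)oxy]-4,10,14-trimethyl-7-(prop-1-en-2-yl)octadeca-2,16-diyne
Conditions: TBSOTf, 2,6-lutidine, CH2Cl2, 0 °C
Reagents that add atoms: tert-butyldimethylsilyl triflate CC(C)(C)[Si](C)(C)OS(=O)(=O)C(F)(F)F
Why: Silylation of the new secondary alcohol removes the last protic group before the alcohol-sensitive alkylidyne catalyst is used.

Step 20
Reactants: 35 acyclic methyl-capped diyne
Product: 36 (1S,4R,5S,8S,12R,13R)-5,13-bis[(tert-butyldimethylsilyl)oxy]-4,8,12-trimethyl-1-(prop-1-en-2-yl)cyclotetradec-10-yne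
Conditions: [Mo(≡CC6H4-4-OMe)(OSiPh3)3] (10 mol %), powdered 5 Å molecular sieves, toluene (2 mM), rt → 60 °C
Reagents that add atoms: none
Why: The molybdenum alkylidyne adds to one methyl-capped alkyne in a [2+2] step to give a metallacyclobutadiene, cycloreversion places the metal on the substrate, and a second [2+2]/retro-[2+2] on the other alkyne forms the C10≡C11 bond while the two caps leave together as 2-butyne. This is ring-closing alkyne metathesis, established for unstrained rings of twelve or more members. The single ring formed is the 14-membered carbocycle, closed end to end between C10 and C11 of the open chain, and a cycloalkyne of this size carries no appreciable angle strain. No stereocentre is created, and the six existing ones (C1, C4, C5, C8, C12, C13) see neither acid nor base. The step needs cyclisation over oligomerisation, which high dilution and capture of 2-butyne by the molecular sieves should secure by pulling every equilibrium toward the ring. It also needs C≡C over C=C selectivity, which the alkylidyne has intrinsically, so the 1,1-disubstituted isopropenyl alkene stays intact, and the bulky silyl ethers keep both oxygens off the Lewis-acidic hexavalent molybdenum centre.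

Step 21
Reactants: 36 cycloalkyne bis-silyl ether
Product: 37 (1S,4R,5S,8S,12R,13R)-4,8,12-trimethyl-1-(prop-1-en-2-yl)cyclotetradec-10-yne-5,13-diol
Conditions: TBAF, THF, rt → 45 °C
Reagents that add atoms: none
Why: Fluoride-mediated Si–O cleavage frees both secondary alcohols, and nothing else in the molecule is fluoride- or base-labile.

Step 22
Reactants: 37 cycloalkyne diol
Product: 39 (1S,4R,5S,8S,12R,13R)-5,13-dihydroxy-4,8,12-trimethyl-1-(prop-1-en-2-yl)cyclotetradecan-10-one, via bicyclic dihydrofuran 38 (not isolated)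
Conditions: Ph3PAuNTf2 (5 mol %), CH2Cl2, rt; then p-TsOH·H2O, THF/H2O, rt
Reagents that add atoms: water O
Why: Hydroxyl-directed alkyne hydration, in which cationic monovalent gold activates the alkyne for anti attack of the C13 hydroxyl on C10 (5-endo-dig hydroalkoxylation, attack at C11 needing a four-membered ring) and acid hydrolysis of the 2,3-dihydrofuran places the carbonyl at C10 only, with the isopropenyl alkene inert and no stereocentre at C9 or C11 to epimerise.

Step 23
Reactants: 39 dihydroxy ketone
Product: 40 (1S,4R,5S,8S,12R,13R)-4,8,12-trimethyl-10-oxo-1-(prop-1-en-2-yl)cyclotetradecane-5,13-diyl diacetate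
Conditions: Ac2O, DMAP (cat.), Et3N, CH2Cl2, rt
Reagents that add atoms: acetic anhydride CC(=O)OC(C)=O
Why: DMAP-catalysed acylation esterifies both secondary alcohols, drawing any C10 hemiketal back to the open hydroxy ketone, and should give the target.

**Compound list**

1 | (R)-carvone, (5R)-2-methyl-5-(prop-1-en-2-yl)cyclohex-2-en-1-one | C=C(C)[C@@H]1CC=C(C)C(=O)C1 | starting material
2 | (1R,4R,6R)-1-methyl-4-(prop-1-en-2-yl)-7-oxabicyclo[4.1.0]heptan-2-one | C=C(C)[C@@H]1C[C@H]2O[C@@]2(C)C(=O)C1 | intermediate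
3 | (2R,3S,5R)-2,3-dihydroxy-2-methyl-5-(prop-1-en-2-yl)cyclohexan-1-one (not isolated) | C=C(C)[C@@H]1C[C@H](O)[C@@](C)(O)C(=O)C1 | intermediate
4 | (3R)-5-oxo-3-(prop-1-en-2-yl)pentanoic acid | C=C(C)[C@@H](CC(=O)O)CC=O | intermediate
5 | tert-butyl (3R)-5-oxo-3-(prop-1-en-2-yl)pentanoate | C=C(C)[C@@H](CC(=O)OC(C)(C)C)CC=O | intermediate
6 | (S)-4-benzyl-3-propionyloxazolidin-2-one | CCC(=O)N1[C@@H](Cc2ccccc2)COC1=O | starting material
7 | (Z)-dibutylboron enolate of 6 (not isolated) | C/C=C(\OB(CCCC)CCCC)N1[C@@H](Cc2ccccc2)COC1=O | intermediate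
8 | O-dibutylboryl aldolate of 9 (not isolated) | CC(C)(C)OC(=O)C[C@H](C(C)=C)C[C@@H](OB(CCCC)CCCC)[C@H](C)C(=O)N1[C@@H](Cc2ccccc2)COC1=O | intermediate
9 | tert-butyl (3R,5R,6S)-7-[(4S)-4-benzyl-2-oxo-1,3-oxazolidin-3-yl]-5-hydroxy-6-methyl-7-oxo-3-(prop-1-en-2-yl)heptanoate | CC(C)(C)OC(=O)C[C@H](C(C)=C)C[C@@H](O)[C@H](C)C(=O)N1[C@@H](Cc2ccccc2)COC1=O | intermediate
10 | tert-butyl (3R,5R,6S)-7-[(4S)-4-benzyl-2-oxo-1,3-oxazolidin-3-yl]-5-[(tert-butyldimethylsilyl)oxy]-6-methyl-7-oxo-3-(prop-1-en-2-yl)heptanoate | CC(C)(C)OC(=O)C[C@H](C(C)=C)C[C@@H](O[Si](C)(C)C(C)(C)C)[C@H](C)C(=O)N1[C@@H](Cc2ccccc2)COC1=O | intermediate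
11 | tert-butyl (3R,5R,6R)-5-[(tert-butyldimethylsilyl)oxy]-7-hydroxy-6-methyl-3-(prop-1-en-2-yl)heptanoate | CC(C)(C)OC(=O)C[C@H](C(C)=C)C[C@@H](O[Si](C)(C)C(C)(C)C)[C@H](C)CO | intermediate
12 | tert-butyl (3R,5R,6S)-5-[(tert-butyldimethylsilyl)oxy]-6-methyl-7-oxo-3-(prop-1-en-2-yl)heptanoate | CC(C)(C)OC(=O)C[C@H](C(C)=C)C[C@@H](O[Si](C)(C)C(C)(C)C)[C@H](C)C=O | intermediate
13 | tert-butyl (3R,5R,6R)-5-[(tert-butyldimethylsilyl)oxy]-6-methyl-3-(prop-1-en-2-yl)oct-7-ynoate | CC(C)(C)OC(=O)C[C@H](C(C)=C)C[C@@H](O[Si](C)(C)C(C)(C)C)[C@H](C)C#C | intermediate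
14 | (3S,5R,6R)-5-[(tert-butyldimethylsilyl)oxy]-6-methyl-3-(prop-1-en-2-yl)oct-7-yn-1-ol | OCC[C@H](C(C)=C)C[C@@H](O[Si](C)(C)C(C)(C)C)[C@H](C)C#C | intermediate
15 | dilithium alkoxide acetylide of 14 (not isolated) | [Li]OCC[C@H](C(C)=C)C[C@@H](O[Si](C)(C)C(C)(C)C)[C@H](C)C#C[Li] | intermediate
16 | (3S,5R,6R)-5-[(tert-butyldimethylsilyl)oxy]-6-methyl-3-(prop-1-en-2-yl)non-7-yn-1-ol | OCC[C@H](C(C)=C)C[C@@H](O[Si](C)(C)C(C)(C)C)[C@H](C)C#CC | intermediate
17 | tert-butyl{[(4R,5R,7R)-9-iodo-4-methyl-7-(prop-1-en-2-yl)non-2-yn-5-yl]oxy}dimethylsilane | ICC[C@H](C(C)=C)C[C@@H](O[Si](C)(C)C(C)(C)C)[C@H](C)C#CC | intermediate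
18 | primary alkyllithium from 17, lithium in place of iodine (not isolated) | [Li]CC[C@H](C(C)=C)C[C@@H](O[Si](C)(C)C(C)(C)C)[C@H](C)C#CC | intermediate
19 | tert-butyldimethyl{[(4R,5R,7S)-4-methyl-7-(prop-1-en-2-yl)-9-(4,4,5,5-tetramethyl-1,3,2-dioxaborolan-2-yl)non-2-yn-5-yl]oxy}silane | CC1(C)OB(CC[C@H](C(C)=C)C[C@@H](O[Si](C)(C)C(C)(C)C)[C@H](C)C#CC)OC1(C)C | intermediate
20 | (S)-citronellal | CC(C)=CCC[C@H](C)CC=O | starting material
21 | (4S)-4,8-dimethylnon-7-en-1-yne | C#CC[C@@H](C)CCC=C(C)C | intermediate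
22 | lithium acetylide of 21 (not isolated) | [Li]C#CC[C@@H](C)CCC=C(C)C | intermediate
23 | (5S)-5,9-dimethyldec-8-en-2-yne | CC#CC[C@@H](C)CCC=C(C)C | intermediate
24 | (4S)-4-methyloct-6-ynal (not isolated) | CC#CC[C@@H](C)CCC=O | intermediate
25 | (4S)-4-methyloct-6-yn-1-ol | CC#CC[C@@H](C)CCCO | intermediate
26 | (4S)-4-methyloct-6-yn-1-yl N,N-diisopropylcarbamate | CC#CC[C@@H](C)CCCOC(=O)N(C(C)C)C(C)C | intermediate
27 | ethyl N,N-diisopropylcarbamate | CCOC(=O)N(C(C)C)C(C)C | starting material
28 | (S)-1-lithioethyl N,N-diisopropylcarbamate, as its (−)-sparteine complex (not isolated) | C[C@H]([Li])OC(=O)N(C(C)C)C(C)C | intermediate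
29 | lithium boronate complex of 28 with 19 (not isolated) | [Li+].C[C@@H](OC(=O)N(C(C)C)C(C)C)[B-]1(CC[C@H](C(C)=C)C[C@@H](O[Si](C)(C)C(C)(C)C)[C@H](C)C#CC)OC(C)(C)C(C)(C)O1 | intermediate
30 | tert-butyldimethyl{[(4R,5R,7S,10R)-4-methyl-7-(prop-1-en-2-yl)-10-(4,4,5,5-tetramethyl-1,3,2-dioxaborolan-2-yl)undec-2-yn-5-yl]oxy}silane | C[C@@H](B1OC(C)(C)C(C)(C)O1)CC[C@H](C(C)=C)C[C@@H](O[Si](C)(C)C(C)(C)C)[C@H](C)C#CC | intermediate
31 | (1R,4S)-1-lithio-4-methyloct-6-yn-1-yl N,N-diisopropylcarbamate, as its (+)-sparteine complex (not isolated) | CC#CC[C@@H](C)CC[C@@H]([Li])OC(=O)N(C(C)C)C(C)C | intermediate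
32 | lithium boronate complex of 31 with 30 (not isolated) | [Li+].CC#CC[C@@H](C)CC[C@H](OC(=O)N(C(C)C)C(C)C)[B-]1(OC(C)(C)C(C)(C)O1)[C@H](C)CC[C@H](C(C)=C)C[C@@H](O[Si](C)(C)C(C)(C)C)[C@H](C)C#CC | intermediate
33 | C5 pinacol boronic ester, boron in the place of the C5 hydroxyl of 34 with the same spatial arrangement (not isolated) | CC#CC[C@@H](C)CC[C@H](B1OC(C)(C)C(C)(C)O1)[C@H](C)CC[C@H](C(C)=C)C[C@@H](O[Si](C)(C)C(C)(C)C)[C@H](C)C#CC | intermediate
34 | (5S,8S,9R,12S,14R,15R)-14-[(tert-butyldimethylsilyl)oxy]-5,9,15-trimethyl-12-(prop-1-en-2-yl)octadeca-2,16-diyn-8-ol | CC#CC[C@@H](C)CC[C@H](O)[C@H](C)CC[C@H](C(C)=C)C[C@@H](O[Si](C)(C)C(C)(C)C)[C@H](C)C#CC | intermediate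
35 | (4R,5R,7S,10R,11S,14S)-5,11-bis[(tert-butyldimethylsilyl)oxy]-4,10,14-trimethyl-7-(prop-1-en-2-yl)octadeca-2,16-diyne | CC#CC[C@@H](C)CC[C@H](O[Si](C)(C)C(C)(C)C)[C@H](C)CC[C@H](C(C)=C)C[C@@H](O[Si](C)(C)C(C)(C)C)[C@H](C)C#CC | intermediate
36 | (1S,4R,5S,8S,12R,13R)-5,13-bis[(tert-butyldimethylsilyl)oxy]-4,8,12-trimethyl-1-(prop-1-en-2-yl)cyclotetradec-10-yne | C=C(C)[C@H]1CC[C@@H](C)[C@@H](O[Si](C)(C)C(C)(C)C)CC[C@H](C)CC#C[C@@H](C)[C@H](O[Si](C)(C)C(C)(C)C)C1 | intermediate
37 | (1S,4R,5S,8S,12R,13R)-4,8,12-trimethyl-1-(prop-1-en-2-yl)cyclotetradec-10-yne-5,13-diol | C=C(C)[C@H]1CC[C@@H](C)[C@@H](O)CC[C@H](C)CC#C[C@@H](C)[C@H](O)C1 | intermediate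
38 | bicyclic 2,3-dihydrofuran: O13 bonded to C10, C10=C11, C5–OH free, all six centres as in 37 (not isolated) | C=C(C)[C@H]1CC[C@@H](C)[C@@H](O)CC[C@H](C)CC2=C[C@@H](C)[C@H](O2)C1 | intermediate
39 | (1S,4R,5S,8S,12R,13R)-5,13-dihydroxy-4,8,12-trimethyl-1-(prop-1-en-2-yl)cyclotetradecan-10-one | C=C(C)[C@H]1CC[C@@H](C)[C@@H](O)CC[C@H](C)CC(=O)C[C@@H](C)[C@H](O)C1 | intermediate
40 | (1S,4R,5S,8S,12R,13R)-4,8,12-trimethyl-10-oxo-1-(prop-1-en-2-yl)cyclotetradecane-5,13-diyl diacetate | C=C(C)[C@H]1CC[C@@H](C)[C@@H](OC(C)=O)CC[C@H](C)CC(=O)C[C@@H](C)[C@H](OC(C)=O)C1 | target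

**Step count**

Total: 23 steps (1–12 fragment A, 13–16 fragment B, 17–23 union, ring closure and endgame).
Longest linear sequence: 19 steps (1–12, then 17–23), from (R)-carvone.

**Steps most likely to fail**

Step 18. The hindered secondary boronic ester 30 may add only reversibly to the lithiated carbamate 31, and the carbamate is a reluctant leaving group. The boronate complex 32 could therefore revert, or the carbenoid could decompose or abstract a propargylic proton, before the 1,2-shift, costing conversion and configurational purity at C5. The fallback changes the way the carbenoid is made and the leaving group it carries. It sets out from alcohol 25, which would be esterified with 2,4,6-triisopropylbenzoyl chloride (Et3N, DMAP) to (4S)-4-methyloct-6-yn-1-yl 2,4,6-triisopropylbenzoate F1. Lithiation with sBuLi/(+)-sparteine and quenching with Me3SnCl would give the storable (1R,4S)-4-methyl-1-(trimethylstannyl)oct-6-yn-1-yl 2,4,6-triisopropylbenzoate F2, whose enantiopurity can be checked and upgraded. Tin–lithium exchange with nBuLi at −78 °C, without diamine or excess base, would regenerate the (1R)-lithio benzoate F3, and addition of 30 would give the benzoate boronate complex F4. The better leaving group should let the 1,2-shift run on warming without Lewis acid to give 33, and NaOH/H2O2 oxidation returns to the route at 34.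

Step 22. Competing attack of the C5 hydroxyl, transannular ketalisation of the enol ether, or slow turnover at the propargylically branched alkyne could divert the hydroalkoxylation, and forcing the hydration could then give C10/C11 ketone mixtures. The fallback delivers the oxygen through silicon instead. It sets out from diol 37, which would be silylated with 1,1,3,3-tetramethyldisilazane to the bis(dimethylsilyl) ether F5. [Cp*Ru(NCMe)3]PF6 would then catalyse intramolecular trans-hydrosilylation in which the C13–O–SiMe2H tether places silicon on C10 in a 6-endo-dig mode, giving the cyclic siloxane F6. Tamao–Fleming oxidation (KF, KHCO3, H2O2) would convert the C10–Si bond into the C10 ketone and free both hydroxyls, returning to the route at 39.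

Step 2. The electron-poor epoxide may open only sluggishly under periodic acid, and long acid exposure could then hydrate or isomerise the isopropenyl group or leave the fission incomplete. The fallback gives up the single acidic operation for two separate events. It sets out from epoxide 2, which would be hydrolysed with dilute HClO4 in THF/H2O at 0 °C to the isolated keto diol 3. Compound 3 would then be cleaved under neutral conditions with NaIO4 in pH 7 buffered aqueous THF, returning to the route at 4. This fallback makes no compound outside the list (F0).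

**Further compounds**

F1 | step 18 | (4S)-4-methyloct-6-yn-1-yl 2,4,6-triisopropylbenzoate | CC#CC[C@@H](C)CCCOC(=O)c1c(C(C)C)cc(C(C)C)cc1C(C)C
F2 | step 18 | (1R,4S)-4-methyl-1-(trimethylstannyl)oct-6-yn-1-yl 2,4,6-triisopropylbenzoate | CC#CC[C@@H](C)CC[C@@H]([Sn](C)(C)C)OC(=O)c1c(C(C)C)cc(C(C)C)cc1C(C)C
F3 | step 18 | (1R,4S)-1-lithio-4-methyloct-6-yn-1-yl 2,4,6-triisopropylbenzoate | CC#CC[C@@H](C)CC[C@@H]([Li])OC(=O)c1c(C(C)C)cc(C(C)C)cc1C(C)C
F4 | step 18 | lithium boronate complex of F3 with 30 | [Li+].CC#CC[C@@H](C)CC[C@H](OC(=O)c1c(C(C)C)cc(C(C)C)cc1C(C)C)[B-]1(OC(C)(C)C(C)(C)O1)[C@H](C)CC[C@H](C(C)=C)C[C@@H](O[Si](C)(C)C(C)(C)C)[C@H](C)C#CC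
F5 | step 22 | bis(dimethylsilyl) ether of 37 | C=C(C)[C@H]1CC[C@@H](C)[C@@H](O[SiH](C)C)CC[C@H](C)CC#C[C@@H](C)[C@H](O[SiH](C)C)C1
F6 | step 22 | cyclic siloxane with O13–SiMe2–C10 and C10=C11, C5 dimethylsilyl ether retained | C=C(C)[C@H]1CC[C@@H](C)[C@@H](O[SiH](C)C)CC[C@H](C)CC2=C[C@@H](C)[C@H](O[Si]2(C)C)C1
F0 | step 2 | none | none
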